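**Strategy.** The sulfide sulfur lies on a C2 axis, so both 12-membered lactone rings (each 2S,5S,11R) come from the same monomer. Each ring is cut at C7–C8. This bond sits in the middle of the unfunctionalised C6–C10 methylene run, remote from every stereocentre. The key step is a chemoselective ring-closing metathesis of an acyclic triene ester. The two terminal alkenes close the macrocycle, and the electron-poor C2=C3 alkene of the enone-ester stays untouched. That alkene then takes up H2S twice in a biomimetic double thia-Michael addition. The sulfide bridge in turn shields C2–C3 while diimide erases the E/Z mixture at C7=C8.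

Key step: step 6

Remark on numbering: C1 is the lactone C=O, C2 the CH–S, C4 the ketone, C5 the carbinol and C11 the CH–CH3. Primes mark the second ring.
Assumption: the natural (2S,2'S) configuration is taken to be the one that macrocycle-controlled, reversible thia-Michael addition to the (E)-4-oxo-2-enoate should favour.

Step 1
Reactants: 1 (R)-propylene oxide; 2 allylmagnesium chloride
Product: 3 (R)-hex-5-en-2-ol
Conditions: CuI (10 mol %), THF, −30 to 0 °C; aq. work-up
Reagents that add atoms: none
Why: Cu-catalysed Grignard opening of a terminal epoxide occurs by SN2 at the unsubstituted CH2, so the C–O stereocentre of 1 is untouched and becomes C11 (R).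

Step 2
Reactants: 4 furfural; 5 allyltributylstannane
Product: 6 (S)-1-(furan-2-yl)but-3-en-1-ol
Conditions: (S)-BINOL (10 mol %), Ti(OiPr)4 (10 mol %), 4 Å MS, CH2Cl2, −20 °C; aq. NaHCO3
Reagents that add atoms: none
Why: In the Keck asymmetric allylation the (S)-BINOL–Ti Lewis acid should direct the allyl group to the Si face of the aldehyde, which sets the future C5 as S.

Step 3
Reactants: 6 (S)-1-(furan-2-yl)but-3-en-1-ol
Product: 7 (S)-tert-butyl[1-(furan-2-yl)but-3-enyloxy]dimethylsilane
Conditions: TBSCl, imidazole, DMF, rt
Reagents that add atoms: tert-butyldimethylsilyl chloride, CC(C)(C)[Si](C)(C)Cl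
Why: Standard silylation blocks the carbinol, so the furan oxidation in step 4 cannot divert into an Achmatowicz pyranone.

Step 4
Reactants: 7 (S)-tert-butyl[1-(furan-2-yl)but-3-enyloxy]dimethylsilane
Product: 10 (S,E)-5-(tert-butyldimethylsilyloxy)-4-oxoocta-2,7-dienoic acid, via Z-enal 8 (not isolated), via E-enal 9 (not isolated)
Conditions: NBS (1.05 equiv), NaHCO3, acetone/H2O, −15 °C; pyridine, rt; then t-BuOH, 2-methyl-2-butene, NaH2PO4, NaClO2, 0 °C to rt
Reagents that add atoms: water, O; sodium chlorite, [Na+].[O-]Cl=O
Why: The electron-rich furan reacts with NBS far faster than the terminal alkene and opens oxidatively to the 4-oxo-2-enal, pyridine isomerises Z to E, and Pinnick oxidation gives the acid without touching C5.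

Step 5
Reactants: 10 (S,E)-5-(tert-butyldimethylsilyloxy)-4-oxoocta-2,7-dienoic acid; 3 (R)-hex-5-en-2-ol
Product: 11 (R)-hex-5-en-2-yl (S,E)-5-(tert-butyldimethylsilyloxy)-4-oxoocta-2,7-dienoate
Conditions: DCC, DMAP (10 mol %), CH2Cl2, 0 °C to rt
Reagents that add atoms: none
Why: Steglich esterification activates the acid only, so the C11–O bond is not broken (retention), and the cold, weakly basic medium leaves C5 and the enone intact.

Step 6
Reactants: 11 (R)-hex-5-en-2-yl (S,E)-5-(tert-butyldimethylsilyloxy)-4-oxoocta-2,7-dienoate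
Product: 12 (2E,5S,11R)-5-(tert-butyldimethylsilyloxy)-4-oxododeca-2,7-dien-11-olide (7E/7Z mixture)
Conditions: Grubbs I catalyst (2 × 5 mol %), CH2Cl2 (1 mM), reflux, argon sparge
Reagents that add atoms: none
Why: This is a ring-closing olefin metathesis by the Chauvin mechanism: the Ru alkylidene loads on one terminal alkene, undergoes [2+2] cycloaddition and cycloreversion with the other, and joins C7 to C8 with loss of ethylene. The closest known reaction type is the macro-RCM of ω-alkenyl alkenoates to 12-membered lactones. The single ring closes end to end, since both termini give up their =CH2 carbons and all twelve ring atoms already sit in the chain. No stereocentre is created, and the C7=C8 geometry is left uncontrolled because step 8 converts both isomers into the same CH2–CH2 unit. The step needs chemoselectivity against the C2=C3 alkene, whose closure onto C7 would give a cyclopentenone; this is secured because C2=C3 is 1,2-disubstituted and flanked by two carbonyls, and the first-generation catalyst does not engage such alkenes. High dilution and removal of ethylene favour the ring over oligomers, and because of the C2 axis this one closure supplies both rings of the target.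

Step 7
Reactants: 12 (2E,5S,11R)-5-(tert-butyldimethylsilyloxy)-4-oxododeca-2,7-dien-11-olide (2 equiv)
Product: 14 bis[(2S,5S,11R)-5-(tert-butyldimethylsilyloxy)-4-oxododec-7-en-11-olid-2-yl] sulfide, via thiol 13 (not isolated)
Conditions: H2S (0.5 equiv, 0.8 M in THF), Et3N (10 mol %), degassed THF, dark, −20 °C to rt
Reagents that add atoms: hydrogen sulfide, S
Why: In this biomimetic double thia-Michael addition sulfur attacks C2 (β to the more activating C4 ketone), thiol 13 adds to a second molecule of 12, attack should come from the peripheral enone face left open by the C5-OTBS and C11-methyl groups, and reversibility under Et3N should let both C2 centres settle as S.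

Step 8
Reactants: 14 bis[(2S,5S,11R)-5-(tert-butyldimethylsilyloxy)-4-oxododec-7-en-11-olid-2-yl] sulfide
Product: 15 bis[(2S,5S,11R)-5-(tert-butyldimethylsilyloxy)-4-oxododecan-11-olid-2-yl] sulfide
Conditions: dipotassium azodicarboxylate (excess, in portions), AcOH, CH2Cl2/MeOH, rt
Reagents that add atoms: none
Why: Diimide reduction transfers H2 concertedly to the isolated C7=C8 and C7'=C8' alkenes, is not poisoned by the sulfide, leaves C=O groups alone, funnels all E/Z isomers into one compound, and its acidic medium suppresses retro-Michael loss at C2.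

Step 9
Reactants: 15 bis[(2S,5S,11R)-5-(tert-butyldimethylsilyloxy)-4-oxododecan-11-olid-2-yl] sulfide
Product: 16 thiocladospolide F
Conditions: HF·pyridine, THF/pyridine, 0 °C to rt
Reagents that add atoms: none
Why: Fluoride-driven desilylation under buffered acidic conditions frees both C5 hydroxyls without the base that would trigger retro-Michael cleavage at C2 or enolisation at C5.

**Compound list**
1 | (R)-propylene oxide | C[C@@H]1CO1 | starting material
2 | allylmagnesium chloride | C=CC[Mg]Cl | starting material
3 | (R)-hex-5-en-2-ol | C[C@@H](O)CCC=C | intermediate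
4 | furfural | O=Cc1ccco1 | starting material
5 | allyltributylstannane | C=CC[Sn](CCCC)(CCCC)CCCC | starting material
6 | (S)-1-(furan-2-yl)but-3-en-1-ol | C=CC[C@H](O)c1ccco1 | intermediate
7 | (S)-tert-butyl[1-(furan-2-yl)but-3-enyloxy]dimethylsilane | C=CC[C@H](O[Si](C)(C)C(C)(C)C)c1ccco1 | intermediate
8 | (S,Z)-5-(tert-butyldimethylsilyloxy)-4-oxoocta-2,7-dienal (not isolated) | O=C/C=C\C(=O)[C@H](CC=C)O[Si](C)(C)C(C)(C)C | intermediate
9 | (S,E)-5-(tert-butyldimethylsilyloxy)-4-oxoocta-2,7-dienal (not isolated) | O=C/C=C/C(=O)[C@H](CC=C)O[Si](C)(C)C(C)(C)C | intermediate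
10 | (S,E)-5-(tert-butyldimethylsilyloxy)-4-oxoocta-2,7-dienoic acid | OC(=O)/C=C/C(=O)[C@H](CC=C)O[Si](C)(C)C(C)(C)C | intermediate
11 | (R)-hex-5-en-2-yl (S,E)-5-(tert-butyldimethylsilyloxy)-4-oxoocta-2,7-dienoate | C=CCC[C@@H](C)OC(=O)/C=C/C(=O)[C@H](CC=C)O[Si](C)(C)C(C)(C)C | intermediate
12 | (2E,5S,11R)-5-(tert-butyldimethylsilyloxy)-4-oxododeca-2,7-dien-11-olide, 7E/7Z mixture | C[C@@H]1CCC=CC[C@H](O[Si](C)(C)C(C)(C)C)C(=O)/C=C/C(=O)O1 | intermediate
13 | (2S,5S,11R)-5-(tert-butyldimethylsilyloxy)-2-mercapto-4-oxododec-7-en-11-olide (not isolated) | C[C@@H]1CCC=CC[C@H](O[Si](C)(C)C(C)(C)C)C(=O)C[C@H](S)C(=O)O1 | intermediate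
14 | bis[(2S,5S,11R)-5-(tert-butyldimethylsilyloxy)-4-oxododec-7-en-11-olid-2-yl] sulfide | C[C@@H]1CCC=CC[C@H](O[Si](C)(C)C(C)(C)C)C(=O)C[C@H](S[C@H]2CC(=O)[C@@H](O[Si](C)(C)C(C)(C)C)CC=CCC[C@@H](C)OC2=O)C(=O)O1 | intermediate
15 | bis[(2S,5S,11R)-5-(tert-butyldimethylsilyloxy)-4-oxododecan-11-olid-2-yl] sulfide | C[C@@H]1CCCCC[C@H](O[Si](C)(C)C(C)(C)C)C(=O)C[C@H](S[C@H]2CC(=O)[C@@H](O[Si](C)(C)C(C)(C)C)CCCCC[C@@H](C)OC2=O)C(=O)O1 | intermediate
16 | thiocladospolide F | C[C@@H]1CCCCC[C@H](O)C(=O)C[C@H](S[C@H]2CC(=O)[C@@H](O)CCCCC[C@@H](C)OC2=O)C(=O)O1 | target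

**Total step count:** 9. **Longest linear sequence:** 8 (steps 2–9, from furfural).

**Steps most likely to fail**

Step 6. The ring closure may lose out to oligomerisation, to sequestration of the catalyst by chelation of the C7 alkylidene to the C4 ketone, or to engagement of the C2=C3 alkene. The fallback masks the enone before the metathesis.
- It sets out from 11. Et3N-catalysed conjugate addition of thioacetic acid should give the acyclic 2-acetylthio diene ester F1 as a C2 epimer mixture.
- F1 has no electron-poor alkene left and can be closed with the more active Grubbs II catalyst to the macrocyclic 2-acetylthio lactone F2.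
- DBU-induced E1cB elimination of thioacetic acid restores the (E)-enone and comes back to the route at 12.

Step 7. The facial selectivity of sulfur delivery at C2 may be poor, and it may differ between the 7E and 7Z rings. The fallback replaces substrate control with catalyst control and builds the bridge in two separate C–S bond formations.
- It sets out from 12. A cinchona-squaramide bifunctional catalyst is used, with the pseudo-enantiomer matched to the 2S outcome chosen by screening. It should add thioacetic acid to give the (2S)-2-acetylthio macrolide F3.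
- NaSMe in MeOH at −20 °C cleaves the thioacetate to thiol 13, which is now isolated.
- The same catalyst adds 13 to a second equivalent of 12, and the route is rejoined at 14.

Step 8. Diimide may reduce the internal macrocyclic alkenes sluggishly or incompletely, and the sulfide may erode through retro-Michael cleavage during long exposure. The fallback saturates the ring before sulfur is introduced.
- It sets out from 12. H2 over Pd/C in EtOAc reduces both alkenes to the saturated keto lactone F4.
- LiHMDS/TMSCl at −78 °C enolises towards the unhindered C3 and gives the silyl enol ether F5.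
- Saegusa–Ito oxidation with Pd(OAc)2 in MeCN gives the saturated-ring (E)-enone macrolide F6.
- H2S (0.5 equiv) with catalytic Et3N then adds twice through the saturated thiol F7, and the route is rejoined at 15.

**Further compounds**
F1 | step 6 | (R)-hex-5-en-2-yl (5S)-2-acetylthio-5-(tert-butyldimethylsilyloxy)-4-oxooct-7-enoate (C2 epimers) | C=CCC[C@@H](C)OC(=O)C(CC(=O)[C@H](CC=C)O[Si](C)(C)C(C)(C)C)SC(C)=O
F2 | step 6 | (5S,11R)-2-acetylthio-5-(tert-butyldimethylsilyloxy)-4-oxododec-7-en-11-olide (C2 epimers, 7E/7Z) | C[C@@H]1CCC=CC[C@H](O[Si](C)(C)C(C)(C)C)C(=O)CC(SC(C)=O)C(=O)O1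
F3 | step 7 | (2S,5S,11R)-2-acetylthio-5-(tert-butyldimethylsilyloxy)-4-oxododec-7-en-11-olide | C[C@@H]1CCC=CC[C@H](O[Si](C)(C)C(C)(C)C)C(=O)C[C@H](SC(C)=O)C(=O)O1
F4 | step 8 | (5S,11R)-5-(tert-butyldimethylsilyloxy)-4-oxododecan-11-olide | C[C@@H]1CCCCC[C@H](O[Si](C)(C)C(C)(C)C)C(=O)CCC(=O)O1
F5 | step 8 | (5S,11R)-5-(tert-butyldimethylsilyloxy)-4-(trimethylsilyloxy)dodec-3-en-11-olide | C[C@@H]1CCCCC[C@H](O[Si](C)(C)C(C)(C)C)C(O[Si](C)(C)C)=CCC(=O)O1
F6 | step 8 | (2E,5S,11R)-5-(tert-butyldimethylsilyloxy)-4-oxododec-2-en-11-olide | C[C@@H]1CCCCC[C@H](O[Si](C)(C)C(C)(C)C)C(=O)/C=C/C(=O)O1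
F7 | step 8 | (2S,5S,11R)-5-(tert-butyldimethylsilyloxy)-2-mercapto-4-oxododecan-11-olide | C[C@@H]1CCCCC[C@H](O[Si](C)(C)C(C)(C)C)C(=O)C[C@H](S)C(=O)O1
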